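**Retrosynthetic overview**

1. The CH2 bridge is cut last (aryl–CH2 by conjugate addition of the phenol, CH2–dienone by aminomethylation), giving 1-(2,6-dihydroxy-4-methoxyphenyl)butan-1-one, a one-carbon aminal and acetylfilicinic acid.
2. The cyclohexadienone ring (C1 ring ketone, C2 acetyl-bearing, C3 and C5 enol carbons, C4 CMe2, C6 bridge-bearing) is built de novo: its C3–C4 and C5–C6 bonds are formed together in a one-pot Claisen–Dieckmann [4+2] annulation of the lithium enolate of methyl isobutyrate (C4–C5 unit) with 3,5-dimethylisoxazole-4-carbonyl chloride (C3, C2, C1, C6 unit).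
3. Enabling feature: the quaternary C4 between the oxygen-bearing carbons C3 and C5 fixes the ring as a non-aromatic cyclohexane-1,3,5-trione, a double acylation product of an isobutyrate; the acetyl carbon, C2 and C1–O form a 2-acyl-1,3-dicarbonyl unit that is carried as a 3-methylisoxazole whose acidic 5-methyl group becomes C6.
4. The isoxazole is then opened by N–O hydrogenolysis and the enaminone is hydrolysed to unveil the acetyl triketone.
5. Ring order: the benzene ring and the isoxazole ring are bought; the carbocyclic dienone ring is closed in step 3; the isoxazole ring is opened in step 4; the two halves are joined in step 6.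

Key step: step 3

Remark: the β-triketones and the enaminone are drawn as one tautomer each, and enolates, ammonium salts and Lewis acid chelates of a numbered compound are treated as forms of that compound.

**Route**

Step 1
Reactants: 1 benzene-1,3,5-triol (phloroglucinol); 2 butanoyl chloride
Product: 3 1-(2,4,6-trihydroxyphenyl)butan-1-one
Conditions: AlCl3 (4 equiv), CH2Cl2–MeNO2, 0 → 40 °C; then ice, aq. HCl
Reagents that add atoms: none
Why: Friedel–Crafts acylation of the threefold symmetric, strongly activated triol should stop at the monoketone, because the first acyl group, held in an AlCl3 chelate, deactivates the ring towards a second acylation, and no stereocentre is formed.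

Step 2
Reactants: 3 1-(2,4,6-trihydroxyphenyl)butan-1-one
Product: 4 1-(2,6-dihydroxy-4-methoxyphenyl)butan-1-one
Conditions: Me2SO4 (1.0 equiv), K2CO3 (1.0 equiv), acetone, reflux
Reagents that add atoms: dimethyl sulfate, COS(=O)(=O)OC
Why: This Williamson-type O-methylation should go to the 4-hydroxyl group, the most acidic one (para to the ketone) and the only one not held in a hydrogen bond to the carbonyl oxygen, as long as one equivalent each of base and dimethyl sulfate is used, and no stereocentre is formed.

Step 3
Reactants: 5 methyl 2-methylpropanoate (used as its lithium enolate); 6 3,5-dimethyl-1,2-oxazole-4-carbonyl chloride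
Product: 8 3,5,5-trimethyl-1,2-benzoxazole-4,6(5H,7H)-dione, via keto ester 7 (not isolated)
Conditions: 5, LiN(iPr)2 (1.05 equiv), THF, −78 °C; add 6, −78 °C; then LiN(SiMe3)2 (2.0 equiv), −78 → 25 °C; aq. HCl
Reagents that add atoms: none
Why: The lithium enolate of 5 is acylated at its fully substituted carbon by acid chloride 6 (crossed Claisen condensation), which joins the CMe2 carbon to the acyl carbon and gives the non-enolisable keto ester 7, and LiN(SiMe3)2 then removes a proton from the 5-methyl group of the isoxazole to give a carbanion, a vinylogous enolate of the new ketone, that attacks the ester carbonyl and expels methoxide (Dieckmann condensation), which joins the former methyl carbon to the former ester carbon. The closest known reaction types are the C-acylation of lithium ester enolates by acid chlorides to α,α-disubstituted β-keto esters and Claisen ring closures through laterally metalated ortho-methyl aryl and heteroaryl carbonyl compounds. The carbocycle is closed in the 6-exo-trig mode, with the C4=C5 bond of the isoxazole holding the carbanion and the keto ester arm cis to each other. No stereocentre is formed, since the only sp3 ring carbons of 8 are a CH2 and a CMe2 group. The step needs C- over O-acylation of the enolate, deprotonation of the 5-methyl and not of the 3-methyl group, and ring closure in preference to retro-Claisen cleavage of 7: the first is the normal course for lithium ester enolates in THF at −78 °C, the second follows because only the 5-methyl group is conjugated with the 4-carbonyl group through the ring C=C bond, and the third is secured by the non-nucleophilic amide base, by the gem-dimethyl group that folds the chain, and by the immediate deprotonation of acidic 8 by the methoxide that is released.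

Step 4
Reactants: 8 3,5,5-trimethyl-1,2-benzoxazole-4,6(5H,7H)-dione
Product: 9 6-(1-aminoethylidene)-2,2-dimethylcyclohexane-1,3,5-trione
Conditions: H2 (1 atm), 10% Pd/C, EtOH, 25 °C
Reagents that add atoms: none
Why: Catalytic hydrogenolysis of the weak N–O bond (reductive isoxazole ring opening) should give the primary enaminone, while the enolised dione and the push-pull C=C bond, being vinylogous acid and amide units, resist hydrogenation, and no stereocentre is formed.

Step 5
Reactants: 9 6-(1-aminoethylidene)-2,2-dimethylcyclohexane-1,3,5-trione
Product: 10 2-acetyl-3,5-dihydroxy-4,4-dimethylcyclohexa-2,5-dien-1-one (acetylfilicinic acid)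
Conditions: 2 M HCl aq., 1,4-dioxane, 90 °C
Reagents that add atoms: water, O
Why: Hydrolysis of the vinylogous amide (enaminone hydrolysis) should proceed by C-protonation, attack of water on the iminium carbon and loss of ammonia, which hot dilute acid removes as ammonium chloride, to give the β-triketone, which is stable under these conditions, and no stereocentre is formed.

Step 6
Reactants: 10 2-acetyl-3,5-dihydroxy-4,4-dimethylcyclohexa-2,5-dien-1-one; 4 1-(2,6-dihydroxy-4-methoxyphenyl)butan-1-one
Product: 13 2-acetyl-6-[(3-butanoyl-2,4-dihydroxy-6-methoxyphenyl)methyl]-3,5-dihydroxy-4,4-dimethylcyclohexa-2,5-dien-1-one (target CNP0378451.0), via Mannich base 11 (not isolated), via enetrione 12 (not isolated)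
Conditions: CH2(NMe2)2 (1.05 equiv), 1,4-dioxane, 25 °C; then 4 (2 equiv), 70 °C
Reagents that add atoms: bis(dimethylamino)methane, CN(C)CN(C)C
Why: Mannich aminomethylation at the only free ring carbon of the acidic triketone 10, thermal elimination of dimethylamine from the Mannich base 11 to the enetrione 12 and Friedel–Crafts-type Michael addition of phenol 4 through one of its two equivalent free ring positions (each flanked by a hydroxyl and the methoxy group) should give the methylene-bridged product, an excess of 4 guarding against a second alkylation, and no stereocentre is formed.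

**Compound list**

1 | benzene-1,3,5-triol (phloroglucinol) | Oc1cc(O)cc(O)c1 | starting material
2 | butanoyl chloride | CCCC(Cl)=O | starting material
3 | 1-(2,4,6-trihydroxyphenyl)butan-1-one | CCCC(=O)c1c(O)cc(O)cc1O | intermediate
4 | 1-(2,6-dihydroxy-4-methoxyphenyl)butan-1-one | CCCC(=O)c1c(O)cc(OC)cc1O | intermediate
5 | methyl 2-methylpropanoate (methyl isobutyrate) | COC(=O)C(C)C | starting material
6 | 3,5-dimethyl-1,2-oxazole-4-carbonyl chloride | Cc1noc(C)c1C(Cl)=O | starting material
7 | methyl 3-(3,5-dimethyl-1,2-oxazol-4-yl)-2,2-dimethyl-3-oxopropanoate | COC(=O)C(C)(C)C(=O)c1c(C)noc1C | intermediate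
8 | 3,5,5-trimethyl-1,2-benzoxazole-4,6(5H,7H)-dione | Cc1noc2CC(=O)C(C)(C)C(=O)c12 | intermediate
9 | 6-(1-aminoethylidene)-2,2-dimethylcyclohexane-1,3,5-trione (primary enaminone; exocyclic C=C drawn with NH2 syn to the C5 carbonyl, geometry labile) | C/C(N)=C1/C(=O)CC(=O)C(C)(C)C1=O | intermediate
10 | 2-acetyl-3,5-dihydroxy-4,4-dimethylcyclohexa-2,5-dien-1-one (acetylfilicinic acid) | CC(=O)C1=C(O)C(C)(C)C(O)=CC1=O | intermediate
11 | 2-acetyl-6-[(dimethylamino)methyl]-3,5-dihydroxy-4,4-dimethylcyclohexa-2,5-dien-1-one (Mannich base) | CN(C)CC1=C(O)C(C)(C)C(O)=C(C(C)=O)C1=O | intermediate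
12 | 2-acetyl-3-hydroxy-4,4-dimethyl-6-methylidenecyclohex-2-ene-1,5-dione (enetrione) | C=C1C(=O)C(C)(C)C(O)=C(C(C)=O)C1=O | intermediate
13 | 2-acetyl-6-[(3-butanoyl-2,4-dihydroxy-6-methoxyphenyl)methyl]-3,5-dihydroxy-4,4-dimethylcyclohexa-2,5-dien-1-one (CNP0378451.0; no stereocentre) | CCCC(=O)c1c(O)cc(OC)c(CC2=C(O)C(C)(C)C(O)=C(C(C)=O)C2=O)c1O | target

**Step count and risks**

Total step count: 6.
Longest linear sequence: 4 steps (steps 3, 4, 5 and 6, from 5 and 6); the phenol branch (steps 1 and 2) joins in step 6.

Steps most likely to fail:

1. Step 6. The capture of the enetrione may lose chemoselectivity: it can add to itself (homodimerisation through carbon or hetero-Diels–Alder dimerisation), the product can be alkylated a second time at its remaining free aromatic position, and the amine base can promote exchange of the methylene bridge between rings. Fallback, with the roles of electrophile and nucleophile reversed: it sets out from 4 and comes back at 13. A phenolic Mannich reaction of 4 (aq. CH2O, Me2NH, EtOH, 25 °C) at one of its two equivalent free positions should give 1-{3-[(dimethylamino)methyl]-2,6-dihydroxy-4-methoxyphenyl}butan-1-one F1. Heating F1 with 10 in 1,4-dioxane at 90 °C should expel dimethylamine to give the ortho-quinone methide 2-butanoyl-3-hydroxy-5-methoxy-6-methylidenecyclohexa-2,4-dien-1-one F2, which is taken up in a Michael addition by the only free ring carbon of the enol 10 to give 13.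

2. Step 3. The ring closure may stall at the hindered ester carbonyl next to the quaternary carbon, the keto ester 7 may fragment by retro-Claisen attack of the released methoxide, or the enolate may be acylated on oxygen in the first stage. Fallback, with a nitrile in place of the ester as the ring-closing electrophile, so that no alkoxide is released and the electrophilic carbon is unhindered: it sets out from 6 and comes back at 8. 2-Methylpropanenitrile, lithiated with LiN(iPr)2 in THF at −78 °C, should be C-acylated by 6 to give 3-(3,5-dimethyl-1,2-oxazol-4-yl)-2,2-dimethyl-3-oxopropanenitrile F3. LiN(SiMe3)2 (THF, −78 → 25 °C) should then bring about a Thorpe–Ziegler ring closure of the 5-methyl carbanion onto the nitrile, which after aqueous work-up gives 6-amino-3,5,5-trimethyl-1,2-benzoxazol-4(5H)-one F4. Enamine hydrolysis of F4 (1 M HCl aq., THF, 50 °C) should give 8.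

3. Step 2. The methylation may run on to the dimethyl ether or attack a chelated ortho hydroxyl group, which would lower the amount of the 4-monoether. Fallback, in which the oxygen pattern is set by selective ether cleavage instead of selective etherification: it sets out from 2 and comes back at 4, so that 1 and 3 are not needed. Friedel–Crafts acylation of 1,3,5-trimethoxybenzene with 2 (AlCl3, CH2Cl2, 0 °C) should give 1-(2,4,6-trimethoxyphenyl)butan-1-one F5. Chelation-directed ether cleavage with BCl3 (excess, CH2Cl2, 0 → 25 °C; aqueous work-up) should remove only the two methyl groups ortho to the ketone and give 4.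

**Further compounds**

F1 | step 6 | 1-{3-[(dimethylamino)methyl]-2,6-dihydroxy-4-methoxyphenyl}butan-1-one | CCCC(=O)c1c(O)cc(OC)c(CN(C)C)c1O
F2 | step 6 | 2-butanoyl-3-hydroxy-5-methoxy-6-methylidenecyclohexa-2,4-dien-1-one | CCCC(=O)C1=C(O)C=C(OC)C(=C)C1=O
F3 | step 3 | 3-(3,5-dimethyl-1,2-oxazol-4-yl)-2,2-dimethyl-3-oxopropanenitrile | N#CC(C)(C)C(=O)c1c(C)noc1C
F4 | step 3 | 6-amino-3,5,5-trimethyl-1,2-benzoxazol-4(5H)-one | Cc1noc2C=C(N)C(C)(C)C(=O)c12
F5 | step 2 | 1-(2,4,6-trimethoxyphenyl)butan-1-one | CCCC(=O)c1c(OC)cc(OC)cc1OC
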